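Readings and results come from a simulation for substances that don't exist, and the scatter is random.

in all of them: L 0.30 M
- Tuesday's: X 2.8 equiv; run made earlier
- Wednesday's: X 4.4 equiv; run made earlier
- flask: X 2.00 equiv; time 20 h

| run | time / h | J / % | L / % |
|---|---|---|---|
| Tuesday's | 2.00 | 56 | 26 |
| Tuesday's | 6.00 | 54 | 1 |
| Tuesday's | 10.0 | 41 | 0 |
| Tuesday's | 15.0 | 30 | 1 |
| Wednesday's | 2.00 | 71 | 6 |
| Wednesday's | 6.00 | 47 | 0 |
| Wednesday's | 10.0 | 31 | 0 |
| Wednesday's | 15.0 | 16 | 2 |

(standard deviation of a reading: 2 percentage points)

- the analysis behind the earlier runs scatters by 2 percentage points, standard deviation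

* equivalents of X to L, everything else as given, that leave most J at 20 h
* the amount of J then, in percent of the L charged
* the amount of J with the amounts as given

- Take the late fall of J as the quantity to reckon with. L stood at 1 % in Tuesday's run and 0 % in Wednesday's at 6.00 h, so from there on I read J as losing, not gaining.
- Time was the first setting I turned by hand. From 6.00 h to 15.0 h, the readings gave J a first-order fall of 0.0653 h⁻¹ on Tuesday and 0.120 h⁻¹ on Wednesday, so I read waiting as costing J at about those rates.
- X was the second setting. I took one equivalent as going into making J, so I divided each rate by the equivalents beyond that one and got 0.0363 h⁻¹ and 0.0352 h⁻¹. Their mean, 0.0357 h⁻¹, I called the drain constant, the pseudo-first-order loss rate of J per equivalent of excess X.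
- L was the third setting, but I could not turn it, as both runs held 0.30 M.
- For this flask, with 2.00 equiv, the drain constant gave J a half-life of 19.4 h. I assumed the flask, with less X, reached at 10.0 h the 54 % that Tuesday's run showed at 6.00 h, which left 37.8 % at 20 h.
- In my reckoning, less than one equivalent left L over and more raised the drain, so I put the best charge a little above one equivalent.
- The forecast put the best charge at 1.35 equiv with 58 % J there, and J as charged at 45 %, this last above my figure, and held that “selectivity worsens at low X”.
- At 20 h the most J was 30.7 %, at 1.38 equiv, and the flask as charged held 27.9 %.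

    X + J → E + G (k = 2.50 × 10⁻⁵ M⁻¹ s⁻¹)
    L + G → Q (k = 5.70 × 10⁻⁵ M⁻¹ s⁻¹)
    J ⇌ Z (K = 1.60, k = 9.70 × 10⁻⁶ s⁻¹)
    L + J → D (k = 1.20 × 10⁻⁴ M⁻¹ s⁻¹)
    L + X → J + G (k = 2.70 × 10⁻⁴ M⁻¹ s⁻¹)

- With the other concentrations as charged, the half-life of J by L + J into D alone was 5.3 h, shorter than the 13 h by X + J into E + G alone. The flask held 8.87 % D at 2.00 h, D counted as two, and J stood at 44.4 % at 10.0 h, below my assumed start. With X then at 1.01 equiv, the drain constant gave 0.0360 h⁻¹, and from then to 20 h J fell at 0.0466 h⁻¹ on average. For the flask with 5.00 equiv, I took Wednesday's 47 % at 6.00 h as its start, the constant brought that down to 6.37 % at 20 h, and that flask held 9.24 %.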